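The open dimer cannot be a fixed share of what reacts. At 1.33 min, ring over open dimer read 0.558 in zeta but 0.362 in delta, so the split moves with the charge.

| setting | zeta | delta | flask |
|---|---|---|---|
| starting material | 10 mM | 15 mM | 20 mM |
| remark | run made earlier | run made earlier |  |
| time |  |  | 15 min |

| run | time / min | open dimer / % | ring / % |
|---|---|---|---|
| zeta | 1.33 | 30.1 | 16.8 |
| zeta | 2.00 | 34.6 | 22.3 |
| zeta | 3.00 | 38.2 | 25.6 |
| zeta | 4.00 | 41.8 | 30.2 |
| zeta | 6.00 | 42.6 | 35.8 |
| zeta | 10.0 | 44.6 | 44.0 |
| zeta | 15.0 | 43.8 | 49.5 |
| delta | 1.33 | 37.8 | 13.7 |
| delta | 2.00 | 42.6 | 18.4 |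
| delta | 3.00 | 46.2 | 22.6 |
| delta | 4.00 | 48.5 | 26.3 |
| delta | 6.00 | 51.0 | 30.2 |
| delta | 10.0 | 51.8 | 35.7 |
| delta | 15.0 | 53.5 | 41.1 |

(scatter of a reading: 1 percentage point)

- amount of open dimer in percent of the starting material charged, at 3.0 min, 8.0 min and 15 min

- percent here means starting material units held: one open dimer counts as two
- a reading or a percentage of ring counts all its forms, free or not

I multiplied each ratio by its charge and got 5.58 mM and 5.44 mM. The ratio therefore goes as one over c(starting material), as it does for a first-order ring route against a second-order dimer route. I called the mean of these readings the split concentration, the c(starting material) at which the two routes take equal amounts: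

s = 5.51 mM

r = s / c(starting material) = 0.275 for the new flask (a selectivity factor)

I then bracketed the new flask with two extreme versions. If the split stayed frozen at r, open dimer would end at:

1 / (1 + r) = 78.4%

If the new flask did no better than delta, it would stay at 53.5%. I placed the real flask between them: its charge stands above delta's, and r grows as c(starting material) falls during the run. Summing the moving split over the whole charge gave my end share of open dimer, the quantity to carry:

1 − r·ln((1 + r)/r) = 57.8%

This lies below the frozen split and above delta. Delta's open dimer gained just 2.5 percentage points from 6.00 min to 15.0 min, so I expected a plateau by 15 min and committed to 57.8% there.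

The forecast gave 51.8%, 57.8% and 59.3%, holding that “ring forms first order and dimer second order, in parallel”, and its last value stands above mine.

The flask gave 52.9%, 57.8% and 58.9%.

    2 starting material → open dimer (k = 23.0 M⁻¹ min⁻¹)
    starting material → ring (k = 0.180 min⁻¹)
    starting material + ring ⇌ idle adduct, settled at all times (K = 230 M⁻¹)

My 57.8% stood 1.1 points below the flask's 58.9%. The same rule, given the flask's start ratio of the two routes, 0.20, yields 64.2%, and the simulated run with the idle adduct taken away ended at 64.6%. The flask with the adduct ended lower, at 58.9%, because starting material tied up beside ring is kept from the dimer route, a difference of 5.6 points.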